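Start with a count you can do at the bench: each electrophile that reacts takes one nucleophile, and each over-reaction product takes one more.

| flask | electrophile | nucleophile | temperature | remark | time |
|---|---|---|---|---|---|
| alder | 0.0057 M | 0.025 M | 75 °C | run made earlier |  |
| larch | 0.017 M | 0.025 M | 86 °C | run made earlier |  |
| red | 0.025 M | 0.0250 M | 80 °C |  | 10 h |
| grey | 0.0080 M | 0.0250 M | 80 °C |  | 10 h |

| run | time / h | target / % | over-reaction product / % |
|---|---|---|---|
| alder | 1.00 | 17.6 | 0.4 |
| alder | 2.00 | 28.8 | 2.8 |
| alder | 3.00 | 37.7 | 5.0 |
| alder | 4.00 | 43.0 | 7.6 |
| alder | 5.00 | 46.6 | 10.5 |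
| larch | 0.417 | 16.2 | 0.6 |
| larch | 1.33 | 34.5 | 3.7 |
| larch | 2.50 | 43.2 | 6.7 |
| larch | 4.00 | 48.7 | 9.9 |
| larch | 5.00 | 49.9 | 10.6 |

(each reading ± 0.3 percentage points)

* the winner by share of target in all that became target or over-reaction product; "neither" if no more than 2 percentage points parts them (red / grey / neither)
* share of target in all that became target or over-reaction product, red
* share of target in all that became target or over-reaction product, grey



On that count, the larch run has spent 48.3% of its nucleophile by 5.00 h, yet its conversion grew by just 1.9 percentage points in the last hour. Charging two nucleophile per electrophile converted gives 89.5%, which suits that slowing.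

So take this rule of thumb. For red it gives 50.0%: the conversion ceiling, nucleophile charged over twice the electrophile charged, with the nucleophile as limiting reagent. Now go round once more. Near that conversion larch reads a share of target (the selectivity) of 86.6%. Putting the over-reaction cost back in lowers the ceiling to 46.9%, so I expect red near that share.

The rule stops working where nucleophile over electrophile passes two, because the ceiling then passes 100%. Grey stands at 3.12, with a ceiling of 156%, more than 100%, so I expect time to end it, not the count. The alder run, with a ceiling of 219%, already reads 81.6% at 57.1% conversion. Grey runs hotter and longer than the alder run, so I expect it lower still, and the alder reading lies 5 points under the larch reading I carry to red, against a margin of 2 points.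

The forecast says red: red 86.5% (81% to 91%), grey 61% (52% to 71%), on the ground that “Nucleophile seems lost at about two per event”.

The flask gives red: red 86.2%, grey 64.1%.

    nucleophile + acid set free ⇌ protonated nucleophile, settled at all times (K = 3500 L mol⁻¹, ΔH = −12.0 kJ mol⁻¹)
    nucleophile + target → over-reaction product (k = 0.00140 L mol⁻¹ s⁻¹, Ea = 79.0 kJ mol⁻¹)
    electrophile + nucleophile → acid set free + target (k = 0.00350 L mol⁻¹ s⁻¹, Ea = 88.0 kJ mol⁻¹)
    (constants at 80 °C)

Red has converted 49.5% at 10.0 h, beside its ceiling of 50.0%, with 4.4% of its nucleophile still free. Now take a neighbour of grey charged with 0.0048 M of electrophile, which is 5.21 equiv of nucleophile. Its ceiling is 260%, again past the border. At 10.0 h it holds 50.0% target and 39.6% over-reaction product. The same count, two per electrophile converted and one more per over-reaction product, leaves 58.0% of the nucleophile, and the flask shows 58% free. Its share of target is 55.8%, lower than grey's 64.1%.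

The numbers in the tables were generated by integration for an exercise.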